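The numbers of this flask stand for no real mixture, and the outcome is calculated.

The constants below put the steps of this stirred flask on widely spaced clocks, so the reckoning starts with who finishes before whom.

    initiator → 2 initiating radical (k1 = 0.037 s⁻¹)
    free monomer + initiating radical → growing radical + monomer in chains (k2 = 5.8 × 10⁶ M⁻¹ s⁻¹)
    free monomer + growing radical → monomer in chains + growing radical, rate k3*[growing radical]*[free monomer] (k3 = 1.3 × 10⁵ M⁻¹ s⁻¹)
    2 growing radical → dead chain (k4 = 2 × 10⁶ M⁻¹ s⁻¹)
    protic impurity + free monomer → quenched substrate (k5 = 340 M⁻¹ s⁻¹)

free monomer 2.0 mM; protic impurity 0.100 mM; initiator 40 µM; time 6.0 s

- a step written with two of one species runs at k times the square of its concentration and takes two of it each time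
- the average divides the monomer in chains by the number of chains, living and dead together; two radicals that join make one chain
- run time (flask): 6.0 s

1. average number of monomer units in a chain (living and dead chains, two that joined counted as one) at 6.0 s
2. part of the free monomer that has reacted at 6.0 s

An initiating radical meets free monomer in about 8.62 × 10⁻⁵ s. Let a be the breakdown constant of the initiator, b the pairing constant of growing radicals, g the growth constant and N the initiator. Making and pairing of growing radicals balance at √(aN/b), which is 0.860 µM at the charge, and at that level their half-life by pairing is 0.291 s, far longer than that meeting time. The protic impurity follows, with a half-life of 1.02 s against free monomer as charged, shorter than the run, so the reckoning takes its 0.100 mM off the free monomer first. Growth then halves the free monomer in 6.20 s, about the length of the run. Last comes the initiator, with a half-life of 18.7 s, longer than the run, so the radical level sags gently with the root of N.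

Free monomer therefore falls pseudo-first-order under a slowly sinking radical level, and that rate integrates in closed form. The radical exposure E, g times the area under the radical level up to time t, is 2gL/a × (1 − exp(−at/2)), with L the starting level: 0.635 at the end of the run. Growth takes the part 1 − exp(−E) of the free monomer that the impurity leaves, so the reacted part is 49.7 %. Chains number the initiator broken down plus half the radicals still growing, 8.35 µM, which gives an average of 107 units.

The forecast gave 107 and 49.5 %, with radicals that “settle within a fraction of a second to a quasi-steady level just under 1 µM”. The simulation gives 107 and 49.4 %.

In this flask free monomer has a half-life by growth of 6.9 s at the end, against 6.4 min by the impurity step. Spread evenly over the run, E means a half-life of 6.55 s, close to the 6.5 s by growth at 2.55 s.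

In the neighbour flask charged with 0.10 mM of initiator, E grows with the root of the charge to 1.00, which gives 65.2 % reacted. That neighbour flask reacts 66.0 %.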